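**Remarks on the chemistry (assumptions)**

- The route is written for the enantiomer of the phosphoric acid TRIP [3,3'-bis(2,4,6-triisopropylphenyl)-1,1'-binaphthyl-2,2'-diyl hydrogen phosphate] that gives 4 in the configuration drawn.
- 13 and 14 are ring and chain tautomers of one substance; 13 is written as the isolated form, and either form enters step 8.
- The ring opening of step 4 is, overall, the loss of two electrons and two protons in two one-electron events.

## Structural features

Compound 17 is a 3,3'-linked bis-flavanone: two 2-(4-methoxyphenyl)chroman-4-one units (ring A the oxygenated benzo ring, ring C the pyranone, ring B the 4-methoxyphenyl group) joined by the single bond C3–C3'. The four stereocenters C2, C3, C3' and C2' stand in a row and are all S. In each ring C the aryl group at C2 and the other half of the molecule at C3 lie on the same face (2,3-cis), and C3 and C3' have the same sense, so the carbon skeleton is C2-symmetric. The symmetry is broken only at the periphery: one ring A is 5,7-dihydroxy, the other 5-hydroxy-7-methoxy. Fragile points are the C3–H and C3'–H bonds next to the ketones (enolisation would turn 2,3-cis into 2,3-trans), the β-aryloxy ketone of each ring C (ring opening from the enolate), the benzylic C2–O1 bonds and the free phloroglucinol-type phenols. The real difficulty is the crowded C3–C3' bond flanked by four stereocenters in the arrangement that base does not favour, in one absolute configuration, together with the distinction of two equivalent 7-hydroxyl groups. The key step uses the fact that C3–C3' joins the α-carbons of two 4-methoxycinnamoyl units in the C2-symmetric sense; this is the trans-1,2-diacyl relation of a head-to-head, all-trans cyclobutane dimer in which C2 and C2' are tied by an extra bond between two 4-methoxybenzylic carbons. That temporary bond is strained and electron-rich, so it can later be cut by oxidation, with O1 and O1' delivered by the two carboxyl groups as a cis-fused bis-lactone whose exo aryl groups correspond to the 2,3-cis relation of 17.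

## Logic of the disconnections

**17 to 16.** The O7'–CH3 bond is cut first. This restores the C2 axis, so everything earlier can be built twofold. The 7-hydroxyl groups of 16 are its most acidic oxygens (para to the ketone, not chelated like the 5-hydroxyls). The forward methylation must touch one of two equivalent, remote hydroxyl groups, which can only be statistical, and it must be neutral so that C3 and C3' are not enolised.

**16 to 15.** The four phenolic O–H bonds are replaced by O–CH2Ph bonds. The phenols must be masked through the organolithium and base steps. Benzyl is chosen because its removal needs neither acid nor base. The forward hydrogenolysis must leave the benzylic C2–O1 bonds and the cis stereocenters untouched.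

**15 to 14 (resting as 13).** The aryl ether bonds O1–C8a and O1'–C8a' are cut. O1 then becomes an alcohol oxygen already sitting on C2 with the right configuration, and ring A becomes an ortho-fluoroaryl ketone. The forward ring closure forms only an O–aryl bond and cannot change C2. Both rings C are removed at once. The demand is that intramolecular fluoride displacement be faster than retro-aldol cleavage and enolisation of the β-hydroxy ketone.

**13 to 7 and 12.** The bonds C4–C4a and C4'–C4a' are cut, making ring A a nucleophile and C4 a lactone carbonyl. This leaves 7, a compact bicycle that holds all four stereocenters and both ring-C oxygens. The forward addition must stop after one aryl group per lactone and must not deprotonate next to the carbonyls.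

**12 to 11, 10, 8 and 9.** The C–Li bond goes back to C–Br, C–Br to C–H, and the two benzyl ethers to 8 and two molecules of 9. Metalation of 10 itself could go between the two ether oxygens or at a benzylic CH2; a bromine atom placed by electrophilic substitution fixes the site ortho to fluorine and para to one ether. The demand is regioselective bromination.

**7 to 6.** Backwards, the lactone bonds O1–C2 and O1'–C2' are cut and C2 is joined to C2'. An acyclic tetrad of stereocenters becomes an all-trans cyclobutane that photochemistry can make; each new C–O bond takes the place of the C–C bond at the same carbon. The forward oxidative cleavage must outrun cycloreversion, and lactonisation must place both aryl groups exo.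

**6 to 4.** The two carboxyl C–OH bonds become C–C bonds to 1-methylimidazol-2-yl groups. The imidazole is the binding site for the chiral acid in the photochemical step and can be removed afterwards by N-methylation. The forward cleavage must not disturb the ring.

**4 to two molecules of 3.** The bonds C3–C3' and C2–C2' are cut (the key disconnection). One ring, two skeletal bonds and four stereocenters are removed, leaving a single achiral enone. 4 as drawn is all-trans and (1R,2R,3S,4S); its C1 and C2 are C3 and C3' of 17, both S. The forward step must give head-to-head regiochemistry, the trans-diacyl diastereomer and one enantiomer.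

**3 to 1 and 2.** The C=C bond is cut by aldol condensation logic, giving two commercial compounds. The forward step must give the E-alkene, which is the thermodynamic outcome.

## Other disconnections considered

**Alternative 1:** The cut is at O1–C8a, C4–C4a and their primed counterparts, so that both rings A arrive as an aryne. The forward key step would treat diacid A1 with two equivalents of the aryne released from silyl triflate A2 by CsF. Each carboxylate oxygen adds to the aryne carbon remote from the flanking benzyloxy group, the aryl anion attacks its own ester carbonyl, and the 2-hydroxyaryl ketone results, giving dienedione A3.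
- In favour: the insertion of arynes into carboxylic acids with acyl migration is an established reaction type. It forms four skeletal bonds in one operation, A1 should be reachable from 1 by a double Stobbe condensation, and the phenols arrive placed for closure of both rings C. In convergence it is the better plan, and in step count it is about equal once the preparation of A2 is included.
- Against: A3 has no stereocenter, so all four must be set in a double oxa-Michael closure. That closure is reversible and is expected to favour 2,3-trans flavanones and both pairings of C3 with C3'. The target is the cis,cis, C2-symmetric isomer in one absolute configuration, and the twisted, cross-conjugated diene-dione offers no obvious handle for a catalyst.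
- Comparison: both plans use the latent symmetry and meet the same final mono-methylation, where they are equal. The chosen plan fixes C3 and C3' before any epimerisable ketone exists and relays C2 and C2' through a rigid bicycle, which this alternative cannot do.

**Alternative 2:** The cut is the same C3–C3' bond together with O1–C2 and O1'–C2', made in one oxidative step on a monomer with a free para-hydroxyl group. Forward, FeCl3 under O2 would convert A4 into its phenoxy radical; two radicals join at the carbons next to the carboxyl groups, and the bis(quinone methide) is captured by the two carboxylates to give the cis-fused exo,exo bis-lactone A5. Double O-methylation of A5 would give 7, and steps 7 to 10 follow unchanged.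
- In favour: this is known chemistry for hydroxycinnamic acids. It reaches the bicyclic core in two steps against four (steps 1 to 4) and avoids the one unprecedented step of the chosen plan; on both points it is the better plan. The relative configuration arises for the same reason in both plans (5-exo capture of a benzylic electrophile by a carboxylate), so there they are equal.
- Against: radical coupling has no element of absolute control, so A5 would form as a racemate and half the material would be lost in a resolution on a base-sensitive bis-lactone. A4 has no ortho substituents and offers the radical several coupling sites (ring carbon, phenoxy oxygen), so the wanted mode is one of several. The later O-methylation must be done without opening the lactones.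
- Comparison: the chosen plan spends two more steps and one risky step to obtain the absolute configuration by catalysis and an unambiguous site of C–C bond formation.

**Alternative 3:** The cut is at the two C2–aryl bonds; C3–C3' is present from the start in bichromone A6. Forward, [Rh(C2H4)2Cl]2 with a chiral diene would transfer the aryl group of A7 to C2 and then C2' of A6. Each rhodium enolate is then protonated at C3 from the face opposite the new aryl group, which would give the cis relation and end at A8, the same compound as 15.
- In favour: asymmetric conjugate arylation of chromones is a known reaction type, the step is the most convergent of the four plans, and from A8 only steps 9 and 10 remain. In reliance on precedented catalysis and in step count after the bichromone it is the better plan.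
- Against: the acceptor is a 3-substituted chromone with a peri benzyloxy group, an α-substituted enone of a class expected to react sluggishly. C3 and C3' would be created by protonation and not by the catalyst, so their pairing (C2-symmetric against meso) and the cis relation rest on kinetic protonation in a basic aqueous medium, where 2,3-cis flavanones can epimerise and ring-open. The second arylation meets a substrate that already bears two stereocenters. A6 itself must be made (reductive homocoupling of a 3-halochromone, four to five steps), so the total is only somewhat shorter.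
- Comparison: the chosen plan sets C3 and C3' in the C–C bond-forming step and exposes them to base only in the last ring closure; this alternative sets C2 and C2' with a well-understood catalyst but leaves C3 and C3' to a protonation.

Key step: step 2

## Steps

**Step 1**
Reactants: 1 4-methoxybenzaldehyde; 2 2-acetyl-1-methylimidazole
Product: 3 (E)-3-(4-methoxyphenyl)-1-(1-methyl-1H-imidazol-2-yl)prop-2-en-1-one
Conditions: NaOH, EtOH/H2O, 0 °C to rt
Reagents that add atoms: none
Why: Claisen–Schmidt (crossed aldol) condensation; the aldehyde cannot enolise, and E1cB loss of water gives the conjugated E-enone as the thermodynamic product.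

**Step 2**
Reactants: 3 (E)-3-(4-methoxyphenyl)-1-(1-methyl-1H-imidazol-2-yl)prop-2-en-1-one (two molecules)
Product: 4 [(1R,2R,3S,4S)-3,4-bis(4-methoxyphenyl)cyclobutane-1,2-diyl]bis[(1-methyl-1H-imidazol-2-yl)methanone]
Conditions: Ir(C11H8N)3 [fac-tris(2-phenylpyridinato)iridium] (1 mol%), enantiopure TRIP (10 mol%), toluene/CH2Cl2, −78 °C, blue LEDs (450 nm), argon
Reagents that add atoms: none
Why: The phosphoric acid binds the imidazole nitrogen and carbonyl of 3, which lowers the triplet energy of the bound enone so that energy transfer from photoexcited Ir(C11H8N)3 reaches it faster than the free enone. The triplet, a 1,2-diradical across the α- and β-carbons, adds to a second molecule of 3 head to head, most plausibly bonding first between the two α-carbons, which leaves the doubly 4-methoxybenzylic 1,4-diradical, the best stabilised of the possible diradicals. After intersystem crossing the four-membered ring closes by radical–radical recombination between the two benzylic carbons, a stepwise formal [2+2] and not a concerted closure. The closest known reaction type is the acid-controlled, triplet-sensitised enantioselective [2+2] photodimerisation of 2-cinnamoylimidazoles used for truxinate synthesis. C1 and C2 of the cyclobutane (C3 and C3' of 17) are set in the first bond formation: their absolute configuration comes from the chiral phosphate, which shields one face of the bound enone, and their trans relation from approach with the two acyl groups apart. C3 and C4 (C2' and C2 of 17) are set at ring closure: the triplet diradical lives long enough to rotate, so each aryl group ends trans to its neighbours, and E/Z isomerisation of 3 under sensitisation is harmless. The step needs head-to-head regiochemistry, the all-trans diastereomer and one enantiomer; the 4-methoxyphenyl groups secure the first through diradical stability, the relaxed diradical the second, and the imidazole as binding site for the acid the third, with low temperature keeping the unbound background slow.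

**Step 3**
Reactants: 4 [(1R,2R,3S,4S)-3,4-bis(4-methoxyphenyl)cyclobutane-1,2-diyl]bis[(1-methyl-1H-imidazol-2-yl)methanone]
Product: 6 (1R,2R,3S,4S)-3,4-bis(4-methoxyphenyl)cyclobutane-1,2-dicarboxylic acid, via bis(acylimidazolium) bis(triflate) 5 (not isolated)
Conditions: MeOTf, CH2Cl2, 0 °C to rt; then H2O, DBU, MeCN, 0 °C; acidic work-up
Reagents that add atoms: water, O; methyl trifluoromethanesulfonate, COS(=O)(=O)C(F)(F)F (its methyl groups and triflate ions are carried only by intermediate 5)
Why: N-methylation turns each acyl imidazole into an acyl imidazolium, a strong acylating agent that water cleaves by addition–elimination with loss of the imidazolium (nucleophilic acyl substitution). The all-trans arrangement is the most stable one, so the base cannot epimerise it to anything lower in energy.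

**Step 4**
Reactants: 6 (1R,2R,3S,4S)-3,4-bis(4-methoxyphenyl)cyclobutane-1,2-dicarboxylic acid
Product: 7 (1S,4S,5S,8S)-4,8-bis(4-methoxyphenyl)-3,7-dioxabicyclo[3.3.0]octane-2,6-dione
Conditions: constant-current electrolysis, graphite anode, Pt cathode, undivided cell, n-Bu4NBF4, MeCN/HFIP (4:1), 2.2 F/mol, 0 °C
Reagents that add atoms: none
Why: Proposed new method: the anode removes one electron from a 4-methoxyphenyl ring (the most easily oxidised site), the radical cation breaks the strained, doubly benzylic C3–C4 bond of the cyclobutane (C2–C2' of 17), the γ-carboxylic acid traps the benzylic cation 5-exo, and the remaining 4-methoxybenzyl radical, far easier to oxidise than the arene, is oxidised at once and trapped by the second acid; the closest known reaction types are the radical-cation cleavage of 1,2-bis(4-methoxyphenyl)cyclobutanes (cycloreversion, dioxygen trapping) and the anodic 1,3-dioxygenation of arylcyclopropanes. Cycloreversion should be slower here than for anethole-type dimers because it would have to expel the radical cation of an electron-poor cinnamic acid. Each aryl group should end exo (trans to the neighbouring carboxyl carbon, on the convex face of the cis-fused bicycle), a preference reinforced by reversible ionisation of the 4-methoxybenzylic C–O bond in the acidic medium, while C1 and C5 keep the configuration set in step 2.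

**Step 5**
Reactants: 8 5-fluororesorcinol; 9 benzyl bromide (two molecules)
Product: 10 1,3-bis(benzyloxy)-5-fluorobenzene
Conditions: K2CO3 (3 equiv), DMF, 60 °C; 9 used as 2.2 equiv
Reagents that add atoms: none
Why: Twofold Williamson ether synthesis, one molecule of 9 for each of the two phenoxides of 8; the aryl fluoride is inert to carbonate.

**Step 6**
Reactants: 10 1,3-bis(benzyloxy)-5-fluorobenzene
Product: 11 1,5-bis(benzyloxy)-2-bromo-3-fluorobenzene
Conditions: NBS, MeCN, 0 °C to rt
Reagents that add atoms: N-bromosuccinimide, O=C1CCC(=O)N1Br
Why: Electrophilic aromatic bromination para to one benzyloxy group and ortho to the other and to fluorine; the position between the two ethers is more hindered, as with other 5-substituted resorcinol diethers.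

**Step 7**
Reactants: 11 1,5-bis(benzyloxy)-2-bromo-3-fluorobenzene (2.4 equiv); 7 (1S,4S,5S,8S)-4,8-bis(4-methoxyphenyl)-3,7-dioxabicyclo[3.3.0]octane-2,6-dione
Product: 13 bis-hemiketal 2,6-bis[2,4-bis(benzyloxy)-6-fluorophenyl]-4,8-bis(4-methoxyphenyl)-3,7-dioxabicyclo[3.3.0]octane-2,6-diol, via [2,4-bis(benzyloxy)-6-fluorophenyl]lithium 12 (not isolated)
Conditions: n-BuLi, THF, −78 °C; then 7 in THF, −78 °C; AcOH quench at −78 °C
Reagents that add atoms: n-butyllithium, [Li]CCCC (its lithium is carried only by intermediate 12)
Why: Bromine–lithium exchange gives an ortho-fluoroaryllithium that is stable at −78 °C and adds to each lactone carbonyl from the convex face; the lithium hemiketalate of a 2,6-disubstituted aryl ketone takes up no second aryl group (aryllithium addition to lactones, as used for C-aryl glycoside lactols). The four stereocenters of 7 are not touched, and the cold acid quench keeps the basic mixture from β-elimination.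

**Step 8**
Reactants: 13 bis-hemiketal (ring tautomer of 14)
Product: 15 (2S,3S,2'S,3'S)-5,5',7,7'-tetrakis(benzyloxy)-2,2'-bis(4-methoxyphenyl)-[3,3'-bichromane]-4,4'-dione, via open-chain dihydroxy diketone 14 (not isolated)
Conditions: KN(SiMe3)2 (2.1 equiv), THF, −78 to 0 °C; AcOH quench at low temperature
Reagents that add atoms: none
Why: Deprotonation opens each hemiketal to the keto alkoxide, whose oxygen on C2 displaces the fluoride ortho to the ketone on C3 in a six-membered intramolecular SNAr (addition–elimination through a Meisenheimer intermediate stabilised by the ortho carbonyl). Only O–aryl bonds form, so C2 and C2' keep the configuration of 7 and the exo aryl groups of the bis-lactone become the 2,3-cis relation. Stoichiometric base and low temperature are chosen to limit enolisation at C3 and C3'.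

**Step 9**
Reactants: 15 (2S,3S,2'S,3'S)-5,5',7,7'-tetrakis(benzyloxy)-2,2'-bis(4-methoxyphenyl)-[3,3'-bichromane]-4,4'-dione
Product: 16 (2S,3S,2'S,3'S)-5,5',7,7'-tetrahydroxy-2,2'-bis(4-methoxyphenyl)-[3,3'-bichromane]-4,4'-dione
Conditions: H2 (1 atm), Pd/C (10 wt% Pd), EtOAc/MeOH, rt
Reagents that add atoms: none
Why: Hydrogenolysis of aryl benzyl ethers under neutral conditions, which flavanones tolerate without cleavage of the C2–O1 bond when the reaction is stopped at full debenzylation; no acid or base is present to epimerise C3.

**Step 10**
Reactants: 16 (2S,3S,2'S,3'S)-5,5',7,7'-tetrahydroxy-2,2'-bis(4-methoxyphenyl)-[3,3'-bichromane]-4,4'-dione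
Product: 17 (2S,3S,2'S,3'S)-5,5',7-trihydroxy-7'-methoxy-2,2'-bis(4-methoxyphenyl)-[3,3'-bichromane]-4,4'-dione
Conditions: Me3SiCHN2 (1.0 equiv), MeOH/toluene, 0 °C
Reagents that add atoms: trimethylsilyldiazomethane, C[Si](C)(C)C=[N+]=[N-] (supplies the CH2 of the new methyl group)
Why: O-Methylation of the most acidic phenol by diazomethane released in the flask; the 7-hydroxyls react, the chelated 5-hydroxyls do not, and no base is present. The two 7-hydroxyls are equivalent by symmetry, so either gives 17; the outcome is statistical, and unreacted 16 and the 7,7'-dimethyl ether are separated, the former being recycled.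

## Compound list

1 | 4-methoxybenzaldehyde | COc1ccc(C=O)cc1 | starting material
2 | 2-acetyl-1-methylimidazole | CC(=O)c1nccn1C | starting material
3 | (E)-3-(4-methoxyphenyl)-1-(1-methyl-1H-imidazol-2-yl)prop-2-en-1-one | COc1ccc(/C=C/C(=O)c2nccn2C)cc1 | intermediate
4 | [(1R,2R,3S,4S)-3,4-bis(4-methoxyphenyl)cyclobutane-1,2-diyl]bis[(1-methyl-1H-imidazol-2-yl)methanone], all-trans head-to-head dimer | Cn1ccnc1C(=O)[C@H]1[C@H](C(=O)c2nccn2C)[C@@H](c2ccc(OC)cc2)[C@@H]1c1ccc(OC)cc1 | intermediate
5 | 2,2'-{[(1R,2R,3S,4S)-3,4-bis(4-methoxyphenyl)cyclobutane-1,2-diyl]dicarbonyl}bis(1,3-dimethylimidazolium) bis(trifluoromethanesulfonate), not isolated | Cn1cc[n+](C)c1C(=O)[C@H]1[C@H](C(=O)c2n(C)cc[n+]2C)[C@@H](c2ccc(OC)cc2)[C@@H]1c1ccc(OC)cc1.[O-]S(=O)(=O)C(F)(F)F.[O-]S(=O)(=O)C(F)(F)F | intermediate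
6 | (1R,2R,3S,4S)-3,4-bis(4-methoxyphenyl)cyclobutane-1,2-dicarboxylic acid | OC(=O)[C@H]1[C@H](C(=O)O)[C@@H](c2ccc(OC)cc2)[C@@H]1c1ccc(OC)cc1 | intermediate
7 | (1S,4S,5S,8S)-4,8-bis(4-methoxyphenyl)-3,7-dioxabicyclo[3.3.0]octane-2,6-dione, cis-fused, both aryl groups exo | COc1ccc([C@H]2OC(=O)[C@H]3[C@@H]2C(=O)O[C@@H]3c2ccc(OC)cc2)cc1 | intermediate
8 | 5-fluororesorcinol | Oc1cc(O)cc(F)c1 | starting material
9 | benzyl bromide | BrCc1ccccc1 | starting material
10 | 1,3-bis(benzyloxy)-5-fluorobenzene | Fc1cc(OCc2ccccc2)cc(OCc2ccccc2)c1 | intermediate
11 | 1,5-bis(benzyloxy)-2-bromo-3-fluorobenzene | Fc1cc(OCc2ccccc2)cc(OCc2ccccc2)c1Br | intermediate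
12 | [2,4-bis(benzyloxy)-6-fluorophenyl]lithium, not isolated | [Li]c1c(F)cc(OCc2ccccc2)cc1OCc1ccccc1 | intermediate
13 | 2,6-bis[2,4-bis(benzyloxy)-6-fluorophenyl]-4,8-bis(4-methoxyphenyl)-3,7-dioxabicyclo[3.3.0]octane-2,6-diol; C1, C4, C5, C8 as in 7; hemiketal carbons C2 and C6 unassigned | COc1ccc([C@H]2OC(O)(c4c(F)cc(OCc5ccccc5)cc4OCc4ccccc4)[C@H]3[C@@H]2C(O)(c2c(F)cc(OCc4ccccc4)cc2OCc2ccccc2)O[C@@H]3c2ccc(OC)cc2)cc1 | intermediate
14 | (2S,3S)-1,4-bis[2,4-bis(benzyloxy)-6-fluorophenyl]-2,3-bis[(S)-hydroxy(4-methoxyphenyl)methyl]butane-1,4-dione, not isolated | COc1ccc([C@@H](O)[C@@H](C(=O)c2c(F)cc(OCc3ccccc3)cc2OCc2ccccc2)[C@H](C(=O)c2c(F)cc(OCc3ccccc3)cc2OCc2ccccc2)[C@H](O)c2ccc(OC)cc2)cc1 | intermediate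
15 | (2S,3S,2'S,3'S)-5,5',7,7'-tetrakis(benzyloxy)-2,2'-bis(4-methoxyphenyl)-[3,3'-bichromane]-4,4'-dione, 2,3-cis and 2',3'-cis | COc1ccc([C@H]2Oc3cc(OCc4ccccc4)cc(OCc4ccccc4)c3C(=O)[C@H]2[C@@H]2C(=O)c3c(OCc4ccccc4)cc(OCc4ccccc4)cc3O[C@@H]2c2ccc(OC)cc2)cc1 | intermediate
16 | (2S,3S,2'S,3'S)-5,5',7,7'-tetrahydroxy-2,2'-bis(4-methoxyphenyl)-[3,3'-bichromane]-4,4'-dione | COc1ccc([C@H]2Oc3cc(O)cc(O)c3C(=O)[C@H]2[C@@H]2C(=O)c3c(O)cc(O)cc3O[C@@H]2c2ccc(OC)cc2)cc1 | intermediate
17 | (2S,3S,2'S,3'S)-5,5',7-trihydroxy-7'-methoxy-2,2'-bis(4-methoxyphenyl)-[3,3'-bichromane]-4,4'-dione | COc1ccc([C@H]2Oc3cc(O)cc(O)c3C(=O)[C@H]2[C@@H]2C(=O)c3c(O)cc(OC)cc3O[C@@H]2c2ccc(OC)cc2)cc1 | target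

## Step count and least certain steps

Total step count: 10. Longest linear sequence: 8 steps (steps 1, 2, 3, 4, 7, 8, 9, 10, from 1 and 2); the aryl branch (steps 5 and 6) joins at step 7.

**Step 4 (new method).** What may go wrong: cycloreversion of the ring-opened radical cation (cleavage of the C1–C2 bond as well, returning two cinnamic acid units), or attack of a carboxyl group on the oxidised arene ring instead of the benzylic carbon, before the first lactone has formed. Radical-cation cyclobutanes are known to revert, and only relative rates decide. Fallback with known reactions, from 4 back to 7: N-methylation of 4 (MeOTf) and methanolysis (MeOH, DBU) would give dimethyl (1R,2R,3S,4S)-3,4-bis(4-methoxyphenyl)cyclobutane-1,2-dicarboxylate F1. Photo-induced electron-transfer oxygenation (9,10-dicyanoanthracene, O2, MeCN, light), a known reaction of 1,2-bis(4-methoxyphenyl)cyclobutanes, would insert dioxygen between the two benzylic carbons to give dimethyl 3,6-bis(4-methoxyphenyl)-1,2-dioxane-4,5-dicarboxylate F2. Reduction of the peroxide bond with Zn in AcOH would give dimethyl (2S,3S)-2,3-bis[hydroxy(4-methoxyphenyl)methyl]butanedioate F3. Warming F3 with TsOH in toluene should close both lactones and equilibrate the benzylic carbons through the 4-methoxybenzylic cation (as in the acid epimerisation of furofuran lignans) to the exo,exo isomer 7. Here an external trap (dioxygen) replaces the internal carboxylate, and the C–O stereocenters are set afterwards under thermodynamic control.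

**Step 2 (key step).** What may go wrong: erosion of enantioselectivity by dimerisation of enone not bound to the acid, and formation of other head-to-head diastereomers, because energy transfer to free 3 competes whenever its triplet energy lies within reach of the sensitiser. Fallback, from 3 back to 4: sensitised dimerisation with an achiral acid (diphenyl phosphate) in place of the chiral one would give the racemate, that is 4 together with its enantiomer [(1S,2S,3R,4R)-3,4-bis(4-methoxyphenyl)cyclobutane-1,2-diyl]bis[(1-methyl-1H-imidazol-2-yl)methanone] F4. Preparative chromatography on a chiral stationary phase then delivers 4. The absolute configuration would come from resolution instead of catalysis.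

**Step 7.** What may go wrong: proton abstraction at C1 or C5 (α to the lactone carbonyls) by the hindered, basic aryllithium, followed by β-elimination of the carboxylate of the other lactone; or loss of lithium fluoride from 12 to an aryne if addition is slow. Fallback, from 7 back to 15: Me3Al and N,O-dimethylhydroxylamine hydrochloride would open both lactones to (2S,3S)-2,3-bis[(S)-hydroxy(4-methoxyphenyl)methyl]-N1,N4-dimethoxy-N1,N4-dimethylbutanediamide F5. Silylation (Et3SiOTf, 2,6-lutidine) would give the bis(triethylsilyl) ether of F5 F6. 12 would then add to the two Weinreb amides, which have no β-leaving group, to give the bis(triethylsilyl) ether of 14 F7. Catalytic n-Bu4NF in THF would remove the silyl groups, and the alkoxides would close both rings by fluoride displacement, which regenerates fluoride, to rejoin the route at 15.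

**Step 8.** What may go wrong: enolisation at C3 and C3' after ring closure (or retro-aldol cleavage before it), because the alkoxide needed for the substitution is also a base and the open form is an aldol; this would erode the 2,3-cis arrangement. Fallback, from 13 back to 15: the closure is run as in step 8 and the product is not purified from its C3/C3' epimers, chiefly (2S,3R,2'S,3'R)-5,5',7,7'-tetrakis(benzyloxy)-2,2'-bis(4-methoxyphenyl)-[3,3'-bichromane]-4,4'-dione F8. The mixture is converted into the bis-enolate with LiN(i-Pr)2 in THF at −78 °C, where ring opening of flavanone enolates is slow. Protonation with AcOH at −78 °C, from the face opposite each C2 aryl group, should re-create the 2,3-cis relation and give 15. The C3 centers would then be set by kinetic protonation instead of being carried through.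

## Further compounds

F1 | step 4 | dimethyl (1R,2R,3S,4S)-3,4-bis(4-methoxyphenyl)cyclobutane-1,2-dicarboxylate | COC(=O)[C@H]1[C@H](C(=O)OC)[C@@H](c2ccc(OC)cc2)[C@@H]1c1ccc(OC)cc1
F2 | step 4 | dimethyl 3,6-bis(4-methoxyphenyl)-1,2-dioxane-4,5-dicarboxylate (C4 and C5 trans as in 4; C3 and C6 as a mixture) | COC(=O)[C@H]1[C@H](C(=O)OC)C(c2ccc(OC)cc2)OOC1c1ccc(OC)cc1
F3 | step 4 | dimethyl (2S,3S)-2,3-bis[hydroxy(4-methoxyphenyl)methyl]butanedioate (carbinol centers as a mixture) | COC(=O)[C@@H]([C@H](C(=O)OC)C(O)c1ccc(OC)cc1)C(O)c1ccc(OC)cc1
F4 | step 2 | [(1S,2S,3R,4R)-3,4-bis(4-methoxyphenyl)cyclobutane-1,2-diyl]bis[(1-methyl-1H-imidazol-2-yl)methanone], enantiomer of 4 | Cn1ccnc1C(=O)[C@@H]1[C@@H](C(=O)c2nccn2C)[C@H](c2ccc(OC)cc2)[C@H]1c1ccc(OC)cc1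
F5 | step 7 | (2S,3S)-2,3-bis[(S)-hydroxy(4-methoxyphenyl)methyl]-N1,N4-dimethoxy-N1,N4-dimethylbutanediamide | COc1ccc([C@@H](O)[C@@H](C(=O)N(C)OC)[C@H](C(=O)N(C)OC)[C@H](O)c2ccc(OC)cc2)cc1
F6 | step 7 | bis(triethylsilyl) ether of F5 | COc1ccc([C@@H](O[Si](CC)(CC)CC)[C@@H](C(=O)N(C)OC)[C@H](C(=O)N(C)OC)[C@H](O[Si](CC)(CC)CC)c2ccc(OC)cc2)cc1
F7 | step 7 | bis(triethylsilyl) ether of 14 | COc1ccc([C@@H](O[Si](CC)(CC)CC)[C@@H](C(=O)c2c(F)cc(OCc3ccccc3)cc2OCc2ccccc2)[C@H](C(=O)c2c(F)cc(OCc3ccccc3)cc2OCc2ccccc2)[C@H](O[Si](CC)(CC)CC)c2ccc(OC)cc2)cc1
F8 | step 8 | (2S,3R,2'S,3'R)-5,5',7,7'-tetrakis(benzyloxy)-2,2'-bis(4-methoxyphenyl)-[3,3'-bichromane]-4,4'-dione, 2,3-trans and 2',3'-trans | COc1ccc([C@H]2Oc3cc(OCc4ccccc4)cc(OCc4ccccc4)c3C(=O)[C@@H]2[C@H]2C(=O)c3c(OCc4ccccc4)cc(OCc4ccccc4)cc3O[C@@H]2c2ccc(OC)cc2)cc1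
A1 | alternative 1 | (2E,3E)-2,3-bis(4-methoxybenzylidene)butanedioic acid | O=C(O)/C(=C/c1ccc(OC)cc1)C(=C/c1ccc(OC)cc1)\C(=O)O
A2 | alternative 1 | 3,5-bis(benzyloxy)-2-(trimethylsilyl)phenyl trifluoromethanesulfonate | C[Si](C)(C)c1c(OS(=O)(=O)C(F)(F)F)cc(OCc2ccccc2)cc1OCc1ccccc1
A3 | alternative 1 | (2E,3E)-1,4-bis[2,4-bis(benzyloxy)-6-hydroxyphenyl]-2,3-bis(4-methoxybenzylidene)butane-1,4-dione | O=C(/C(=C/c1ccc(OC)cc1)C(=C/c1ccc(OC)cc1)\C(=O)c1c(O)cc(OCc2ccccc2)cc1OCc1ccccc1)c1c(O)cc(OCc2ccccc2)cc1OCc1ccccc1
A4 | alternative 2 | (E)-4-hydroxycinnamic acid | OC(=O)/C=C/c1ccc(O)cc1
A5 | alternative 2 | (1S,4S,5S,8S)-4,8-bis(4-hydroxyphenyl)-3,7-dioxabicyclo[3.3.0]octane-2,6-dione, cis-fused, exo,exo | Oc1ccc(cc1)[C@H]1OC(=O)[C@H]2[C@@H]1C(=O)O[C@@H]2c1ccc(O)cc1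
A6 | alternative 3 | 5,5',7,7'-tetrakis(benzyloxy)-3,3'-bichromone | O=c1c(-c2coc3cc(OCc4ccccc4)cc(OCc4ccccc4)c3c2=O)coc2cc(OCc3ccccc3)cc(OCc3ccccc3)c12
A7 | alternative 3 | 4-methoxyphenylboronic acid | COc1ccc(B(O)O)cc1
A8 | alternative 3 | (2S,3S,2'S,3'S)-5,5',7,7'-tetrakis(benzyloxy)-2,2'-bis(4-methoxyphenyl)-[3,3'-bichromane]-4,4'-dione, identical with 15 | COc1ccc([C@H]2Oc3cc(OCc4ccccc4)cc(OCc4ccccc4)c3C(=O)[C@H]2[C@@H]2C(=O)c3c(OCc4ccccc4)cc(OCc4ccccc4)cc3O[C@@H]2c2ccc(OC)cc2)cc1
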